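**Plan**

- Retrosynthesis: the two phenols are masked as benzyl ethers and an ethoxycarbonyl group is put back on C3 of the lactone. Two bonds are then cut in one operation: C3–CH2 to the dimethoxyphenyl ring, and aryl–CH2 of the catechol side chain on C4.
- Enabling feature: C4 of the γ-lactone carries the catechol ring through a single CH2 and sits next to the carbonyl-bearing C3. C3, C4 and that CH2 can therefore be the three atoms of a cyclopropane fused to the lactone ring, which the aryl group opens at the CH2.
- Forward order: lactone and cyclopropane rings arise together from diethyl malonate and (R)-epichlorohydrin. The aryl Grignard reagent and the dimethoxybenzyl bromide are then joined to this core in one flask. Ester removal, equilibration at C3 and debenzylation finish the route.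
- Stereochemistry: C4 comes from (R)-epichlorohydrin (one inversion during cyclopropane closure, untouched afterwards). C3 is set last, trans to C4, by thermodynamic equilibration, giving (3R,4R).

Key step: step 5

**Route**

Step 1
Reactants: 1 diethyl malonate; 2 (R)-epichlorohydrin
Product: 3 ethyl (1S,5R)-2-oxo-3-oxabicyclo[3.1.0]hexane-1-carboxylate
Conditions: NaOEt (1.05 equiv), EtOH, 0 °C then 75 °C
Reagents that add atoms: none
Why: This is the established malonate–epichlorohydrin cyclopropanation cascade, in which the malonate anion opens the epoxide at its CH2, the chlorohydrin alkoxide closes to a new epoxide, a 3-exo-tet attack of the malonate carbanion on the secondary epoxide carbon forms the cyclopropane with one inversion and the freed alkoxide lactonises onto the cis ester, so that C5 should be (R) and the obligatory cis ring fusion makes C1 (S).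

Step 2
Reactants: 4 4-bromocatechol
Product: 5 1,2-bis(benzyloxy)-4-bromobenzene
Conditions: BnBr (2.3 equiv), K2CO3, DMF, 60 °C, under N2
Reagents that add atoms: benzyl bromide, BrCc1ccccc1
Why: Williamson ether synthesis on both phenols should proceed cleanly with a reactive benzylic halide and carbonate base, and the benzyl ethers tolerate organomagnesium and organocopper reagents while being removable by hydrogenolysis at the end.

Step 3
Reactants: 5 1,2-bis(benzyloxy)-4-bromobenzene
Product: 6 3,4-bis(benzyloxy)phenylmagnesium bromide (THF solution, titrated and used directly)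
Conditions: Mg turnings, I2 (cat.), THF, 45 °C
Reagents that add atoms: magnesium, [Mg]
Why: Grignard reagent formation by insertion of magnesium into the aryl C–Br bond is routine for alkoxy-substituted bromoarenes, and aryl benzyl ethers are inert to the reagent.

Step 4
Reactants: 7 3,4-dimethoxybenzyl alcohol
Product: 8 3,4-dimethoxybenzyl bromide
Conditions: PBr3 (0.4 equiv), CH2Cl2, 0 °C; used freshly prepared
Reagents that add atoms: phosphorus tribromide, BrP(Br)Br
Why: Bromination of a benzylic alcohol with PBr3 proceeds through a phosphite ester that bromide displaces, which should be fast for this electron-rich benzylic position.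

Step 5
Reactants: 3 ethyl (1S,5R)-2-oxo-3-oxabicyclo[3.1.0]hexane-1-carboxylate; 6 3,4-bis(benzyloxy)phenylmagnesium bromide; 8 3,4-dimethoxybenzyl bromide
Product: 10 ethyl (3R,4R)-4-[3,4-bis(benzyloxy)benzyl]-3-(3,4-dimethoxybenzyl)-2-oxotetrahydrofuran-3-carboxylate, via bromomagnesium lactone ester enolate 9 (not isolated)
Conditions: CuBr·SMe2 (10 mol %), 6 (1.3 equiv), THF, −40 to −20 °C; then DMPU, 8 (2.5 equiv), −20 to 40 °C
Reagents that add atoms: none
Why: Transmetalation of 6 to monovalent copper gives an arylcuprate that attacks the unsubstituted cyclopropane carbon C6 of 3 in an SN2-like homoconjugate addition, the C1–C6 bond breaking toward the carbon that bears both carbonyl groups, and reductive elimination from the transient trivalent copper species forms the aryl–CH2 bond and leaves the chelated enolate 9. The closest known reaction type is the copper-catalysed Grignard opening of cyclopropane-1,1-dicarbonyl compounds, established for this very lactone, followed by C-alkylation of a 2-alkoxycarbonyl-γ-butyrolactone enolate with a benzylic halide, here run in the same flask after addition of DMPU. No ring is closed; the three-membered ring is opened with release of strain. C4 is a spectator and keeps the configuration brought in from 2, while the new quaternary centre C3 is set by approach of 8 to the enolate face opposite the C4 benzyl group, which should give the (3R) ester; this centre is temporary, since the ester is removed in step 6. The step needs attack at the cyclopropane CH2 and not at the ring-fusion CH or a carbonyl group, which the soft organocopper nucleophile, the low temperature and the lower substitution of that carbon secure, and it needs C- over O-alkylation, which the soft benzylic bromide favours. The Grignard reagent is kept near one equivalent and 8 is used in excess, so that copper-catalysed aryl–benzyl coupling of leftover 6 does not starve the enolate of electrophile.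

Step 6
Reactants: 10 ethyl (3R,4R)-4-[3,4-bis(benzyloxy)benzyl]-3-(3,4-dimethoxybenzyl)-2-oxotetrahydrofuran-3-carboxylate
Product: 11 (4R)-4-[3,4-bis(benzyloxy)benzyl]-3-(3,4-dimethoxybenzyl)dihydrofuran-2(3H)-one (mixture of C3 epimers)
Conditions: LiCl, H2O, DMSO, 150 °C
Reagents that add atoms: none
Why: In this Krapcho dealkoxycarbonylation chloride de-ethylates the ester activated by the geminal lactone carbonyl, the carboxylate loses CO2 and the lactone enolate is protonated by water, which is not expected to be selective at C3 and is corrected in step 7.

Step 7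
Reactants: 11 (4R)-4-[3,4-bis(benzyloxy)benzyl]-3-(3,4-dimethoxybenzyl)dihydrofuran-2(3H)-one (mixture of C3 epimers)
Product: 12 (3R,4R)-4-[3,4-bis(benzyloxy)benzyl]-3-(3,4-dimethoxybenzyl)dihydrofuran-2(3H)-one
Conditions: DBU (0.5 equiv), toluene, 90 °C
Reagents that add atoms: none
Why: Base-mediated epimerisation through the lactone enolate is a thermodynamic equilibration, and since the trans arrangement of the two benzyl groups on the five-membered ring is the more stable one, C3 should settle as (R) next to the fixed (R)-C4, which is not acidic and is not touched.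

Step 8
Reactants: 12 (3R,4R)-4-[3,4-bis(benzyloxy)benzyl]-3-(3,4-dimethoxybenzyl)dihydrofuran-2(3H)-one
Product: 13 (3R,4R)-4-(3,4-dihydroxybenzyl)-3-(3,4-dimethoxybenzyl)dihydrofuran-2(3H)-one
Conditions: H2 (1 atm), 10% Pd/C, EtOAc–EtOH, rt; filtration and concentration under N2
Reagents that add atoms: none
Why: Catalytic hydrogenolysis of aryl benzyl ethers over Pd/C under neutral conditions should free the catechol without touching the lactone, the aryl methyl ethers or either stereocentre.

**Compound list**

1 | diethyl malonate | CCOC(=O)CC(=O)OCC | starting material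
2 | (R)-epichlorohydrin | ClC[C@H]1CO1 | starting material
3 | ethyl (1S,5R)-2-oxo-3-oxabicyclo[3.1.0]hexane-1-carboxylate | CCOC(=O)[C@]12C[C@H]1COC2=O | intermediate
4 | 4-bromocatechol | Oc1ccc(Br)cc1O | starting material
5 | 1,2-bis(benzyloxy)-4-bromobenzene | Brc1ccc(OCc2ccccc2)c(OCc2ccccc2)c1 | intermediate
6 | 3,4-bis(benzyloxy)phenylmagnesium bromide | Br[Mg]c1ccc(OCc2ccccc2)c(OCc2ccccc2)c1 | intermediate
7 | 3,4-dimethoxybenzyl alcohol | COc1ccc(CO)cc1OC | starting material
8 | 3,4-dimethoxybenzyl bromide | COc1ccc(CBr)cc1OC | intermediate
9 | bromomagnesium enolate of ethyl (4R)-4-[3,4-bis(benzyloxy)benzyl]-2-oxotetrahydrofuran-3-carboxylate | CCOC(=O)C1=C(O[Mg]Br)OC[C@@H]1Cc1ccc(OCc2ccccc2)c(OCc2ccccc2)c1 | intermediate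
10 | ethyl (3R,4R)-4-[3,4-bis(benzyloxy)benzyl]-3-(3,4-dimethoxybenzyl)-2-oxotetrahydrofuran-3-carboxylate | COc1ccc(C[C@@]2(C(=O)OCC)C(=O)OC[C@@H]2Cc2ccc(OCc3ccccc3)c(OCc3ccccc3)c2)cc1OC | intermediate
11 | (4R)-4-[3,4-bis(benzyloxy)benzyl]-3-(3,4-dimethoxybenzyl)dihydrofuran-2(3H)-one, mixture of C3 epimers | COc1ccc(CC2C(=O)OC[C@@H]2Cc2ccc(OCc3ccccc3)c(OCc3ccccc3)c2)cc1OC | intermediate
12 | (3R,4R)-4-[3,4-bis(benzyloxy)benzyl]-3-(3,4-dimethoxybenzyl)dihydrofuran-2(3H)-one | COc1ccc(C[C@H]2C(=O)OC[C@@H]2Cc2ccc(OCc3ccccc3)c(OCc3ccccc3)c2)cc1OC | intermediate
13 | (3R,4R)-4-(3,4-dihydroxybenzyl)-3-(3,4-dimethoxybenzyl)dihydrofuran-2(3H)-one | COc1ccc(C[C@H]2C(=O)OC[C@@H]2Cc2ccc(O)c(O)c2)cc1OC | target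

**Step count**

Total: 8 steps. Longest linear sequence: 6 steps (steps 2, 3, 5, 6, 7, 8, from 4-bromocatechol).

**Steps most likely to fail**

Step 5. The chelated magnesium enolate may be alkylated only sluggishly, while the copper catalyst and leftover Grignard reagent consume the benzylic bromide by cross-coupling. Some carbonyl addition by the Grignard reagent is also possible. The fallback separates the two bond formations. It sets out from 3 and 6: the copper-catalysed opening is run alone and quenched with dilute HCl, giving ethyl (4R)-4-[3,4-bis(benzyloxy)benzyl]-2-oxotetrahydrofuran-3-carboxylate F1. Its sodium enolate (NaH, DMF, 0 °C) is then alkylated with 8 in a standard malonate-type C-alkylation, free of copper and of residual Grignard reagent. The route is rejoined at 10.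

Step 6. De-ethylation by chloride may be slow at an ester flanked by a quaternary carbon, and prolonged heating could degrade the material. The fallback replaces nucleophilic dealkylation by hydrolysis and thermal decarboxylation. It sets out from 10: KOH in EtOH–H2O at reflux opens the lactone and saponifies the ester to dipotassium 2-[(2R)-1-[3,4-bis(benzyloxy)phenyl]-3-hydroxypropan-2-yl]-2-(3,4-dimethoxybenzyl)propanedioate F2. Acidification with HCl relactonises to (4R)-4-[3,4-bis(benzyloxy)benzyl]-3-(3,4-dimethoxybenzyl)-2-oxotetrahydrofuran-3-carboxylic acid F3. Heating F3 in toluene at 110 °C expels CO2, and the route is rejoined at 11.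

Step 7. Equilibration may stop with a persistent share of the cis lactone that is hard to remove. The fallback sets the trans relationship under kinetic control instead. It sets out from 3 and 6: opening with an acidic quench as above gives the lactone ester F1. Its Krapcho dealkoxycarbonylation (LiCl, H2O, DMSO, 140 °C, here at a tertiary and not a quaternary carbon) gives (R)-4-[3,4-bis(benzyloxy)benzyl]dihydrofuran-2(3H)-one F4. The lithium enolate (LiN(SiMe3)2, THF, −78 °C) is alkylated with 8 on the face opposite the C4 substituent, the usual course for β-benzyl-γ-butyrolactones. The route is rejoined at 12, bypassing 10 and 11.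

**Further compounds**

F1 | step 5 | ethyl (4R)-4-[3,4-bis(benzyloxy)benzyl]-2-oxotetrahydrofuran-3-carboxylate (C3 epimers) | CCOC(=O)C1C(=O)OC[C@@H]1Cc1ccc(OCc2ccccc2)c(OCc2ccccc2)c1
F2 | step 6 | dipotassium 2-[(2R)-1-[3,4-bis(benzyloxy)phenyl]-3-hydroxypropan-2-yl]-2-(3,4-dimethoxybenzyl)propanedioate | COc1ccc(CC(C(=O)[O-])(C(=O)[O-])[C@H](CO)Cc2ccc(OCc3ccccc3)c(OCc3ccccc3)c2)cc1OC.[K+].[K+]
F3 | step 6 | (4R)-4-[3,4-bis(benzyloxy)benzyl]-3-(3,4-dimethoxybenzyl)-2-oxotetrahydrofuran-3-carboxylic acid (C3 epimers) | COc1ccc(CC2(C(=O)O)C(=O)OC[C@@H]2Cc2ccc(OCc3ccccc3)c(OCc3ccccc3)c2)cc1OC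
F4 | step 7 | (R)-4-[3,4-bis(benzyloxy)benzyl]dihydrofuran-2(3H)-one | O=C1C[C@@H](Cc2ccc(OCc3ccccc3)c(OCc3ccccc3)c2)CO1
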